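The constants are assumed; the rest is arithmetic.

The number to find first is 1.3 mM, the level of dissolved partner that the step to target needs.

    partner + second catalyst + intermediate ⇌ second catalyst + target (K1 = 370 L mol⁻¹, k1 = 940 L² mol⁻² min⁻¹, Ea1 = 59.0 kJ mol⁻¹, ΔH1 = −12.0 kJ mol⁻¹)
    intermediate → decomposed reagent (k2 = 0.0043 min⁻¹, Ea2 = 121 kJ mol⁻¹)
    gas ⇌ partner, rate k3*(csat - [partner]) (k3 = 4.6 min⁻¹, csat = 1.3 mM)
    starting material + free catalyst ⇌ free catalyst + intermediate (K4 = 2.3, k4 = 7.0 L mol⁻¹ min⁻¹, Ea4 = 58.0 kJ mol⁻¹, ΔH4 = 11.0 kJ mol⁻¹)
    (constants at 100 °C)

| flask | starting material | gas | free catalyst | second catalyst | temperature | time |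
|---|---|---|---|---|---|---|
| alder | 20 mM | 1.3 mM (held) | 0.44 mM | 1.4 mM | 80 °C | 8.0 h |
| oak | 20 mM | 1.3 mM (held) | 0.44 mM | 1.4 mM | 100 °C | 8.0 h |

- the flask with the highest amount of intermediate, in percent of the starting material charged ("all alike" if they lie within 1.5 percentage points) (alder / oak / all alike)
- final intermediate, as a percentage of the starting material charged, in alder
- final intermediate, as a percentage of the starting material charged, in oak

- at the start none of partner is dissolved
- the list of constants is for 100 °C, to be carried to other temperatures by the activation energies and enthalpies

In the first instants, partner fills up from the gas within about 0.217 min. The gas can bring 5.98 mM min⁻¹. Even with the whole charge present as intermediate, the step to target would use 0.0342 mM min⁻¹, far less than that, so you can hold partner at 1.3 mM. Both catalysts are given back by their steps. Each step therefore turns over a fixed fraction of its own species per minute, which is the pseudo-first-order picture, and two such fractions are what you need: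

Feed, starting material to intermediate: oak 0.00308 min⁻¹, alder 0.00107 min⁻¹

Drain, intermediate to target and decomposed reagent: oak 0.00601 min⁻¹, alder 0.00106 min⁻¹

The quantity to carry is the feed-to-drain ratio, feed divided by drain: 1.01 in alder and 0.512 in oak, lower in the hotter flask.

In the middle of the run, intermediate climbs while feed times the fraction of starting material beats drain times the fraction of intermediate. Dropping the two return steps, which makes this rough, the top comes at ln(drain/feed)/(drain − feed):

Top of intermediate: oak 3.80 h, alder 15.7 h

So at the end, 8.0 h, oak is past its top and alder is still climbing. The fraction of the charge standing as intermediate is: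

ratio/(1 − ratio) × (exp(−feed × time) − exp(−drain × time))

Alder: 30.8%

Oak: 18.1%

Most: alder

The forecast names alder, with 28.2% in alder (range 27% to 29.4%) and 20% in oak (19% to 21%). Its grounds: “Decomposition's high activation energy hurts the hotter flask, so alder holds more.” Its figures differ from mine, but the order is the same.

The simulation gives alder, with 28.2% in alder and 20.0% in oak, as the forecast said. Partner stands at 1.30 mM in alder, and the delay in filling it made no difference to the intermediate in alder or oak. Alder has not come to rest at 8.0 h: its ratio of 1.01 put the top near 15.7 h, and the same flask left until 20 h reads 34.0%, against 35.9% by the same reckoning. At 80.0 h alder would still hold 17.4% intermediate, 11.7% starting material and 58.2% decomposed reagent, while oak would hold 0.0254% intermediate and 99.9% decomposed reagent.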